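The numbers in the tables stem from a simulated flask on assumed constants.

4 questions stand on 3 flasks:

| setting | Sunday's | spring | noon | dusk |
|---|---|---|---|---|
| starting complex | 0.13 mM | 0.20 mM | 0.20 mM | 0.20 mM |
| incoming ligand | 1.2 equiv | 1.20 equiv | 1.00 equiv | 4.00 equiv |
| leaving ligand | 0.50 equiv | 0.500 equiv | 0.500 equiv | 0.500 equiv |
| remark | run made earlier |  |  |  |
| time |  | 15 min | 15 min | 15 min |
Sunday's run (percent of the starting complex charged)

| time / min | complex with three exchanged / % | starting complex / % |
|---|---|---|
| 0.417 | 3.7 | 50.1 |
| 1.00 | 3.2 | 38.2 |
| 2.00 | 1.1 | 35.7 |
| 3.00 | 0.8 | 35.0 |

(scatter of a reading: 0.3 percentage points)
* which of these holds the largest part of the starting complex at the end of spring (complex with two exchanged / complex with one exchanged / starting complex / complex with three exchanged)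
* which of these holds the largest part of the starting complex at the end of noon (complex with two exchanged / complex with one exchanged / starting complex / complex with three exchanged)
* which of these holds the largest part of the starting complex at the end of dusk (complex with two exchanged / complex with one exchanged / starting complex / complex with three exchanged)
* how much complex with three exchanged is there at the end of spring, in percent of the starting complex charged

Sunday's run looks contradictory. It had 1.2 equiv of incoming ligand, more than one per complex, yet the reading of starting complex stalls at 35.0% after 3.00 min, having stood at 35.7% at 2.00 min. My reading is that incoming ligand is the limiting reagent and that already exchanged complexes compete for it. Suppose the charge X, in equivalents, has reacted in full, and let T be c(complex with three exchanged) + c(isomer of the product), each as a share of the complex charged. Counting complexes and then exchanges gives: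

c(starting complex) + c(complex with one exchanged) + c(complex with two exchanged) + T = 1

c(complex with one exchanged) + 2 c(complex with two exchanged) + 3 T = X

Subtracting the first from the second gives:

c(complex with two exchanged) − c(starting complex) + 2 T = X − 1

So, once the charge has reacted in full, the complex with two exchanged leads the starting complex when T stays below the crossover share, half the surplus of ligand over one equivalent. For spring, the crossover share is 10.0%. Sunday's readings have no column for the isomer, so they give no direct reading of T.

The forecast names complex with two exchanged for spring, starting complex for noon and complex with three exchanged for dusk, with 0.7% of complex with three exchanged at the end of spring (range 0.2% to 1.2%). It takes T near 8%, "so the two-exchanged complex narrowly leads".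

Among the species asked about, spring gives starting complex, noon starting complex and dusk complex with three exchanged, and complex with three exchanged at the end of spring stands at 0.940%. starting complex + incoming ligand → leaving ligand + complex with one exchanged (k = 290 /M/s); complex with one exchanged + incoming ligand → leaving ligand + complex with two exchanged (k = 540 /M/s); complex with two exchanged + incoming ligand → leaving ligand + complex with three exchanged (k = 340 /M/s); complex with three exchanged ⇌ isomer of the product (K = 15.0, k = 0.0560 /s)

In spring, with 0% of incoming ligand left, T is 15.0%, above the crossover share of 10.0%, and starting complex at 35.4% stands ahead of complex with two exchanged at 25.3%. In spring, complex with three exchanged and its isomer relax with a half-life of 0.193 min, far shorter than the 15 min of the run, and complex with three exchanged still stands at 0.940% after 150 min.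

The spring recipe with 2.00 equiv of incoming ligand instead has a crossover share of 50.0%. With 0% of incoming ligand left, its computed T is 43.6%, below that, and complex with two exchanged at 27.6% does lead starting complex at 14.9%.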